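**Retrosynthetic overview** (ring A = the 3‑hydroxy‑5‑methoxyphenyl ring, numbered C1 (OH), C3 (OMe), C5 (chain); ring B = the 3,5‑dihydroxyphenyl ring)
1. The strategy rests on ring A, a benzene ring with OH on C1, OMe on C3 and the C14 chain on C5 (all meta). It is cut at C1–C2 and C3–C4: C1, C4, C5 and C6 are the four carbons of a 3‑alkylcyclobut‑2‑enone (C1 = carbonyl carbon, its oxygen becomes the free OH), and C2/C3 are the two carbons of methoxyacetylene, so OH and OMe are different from the moment the ring exists.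
2. The cyclobutenone is made by 1,2‑addition of the chain Grignard reagent to 3‑ethoxycyclobut‑2‑enone and acid transposition. A ketene [2+2] onto a terminal alkyne is avoided because it would not spare the chain C=C.
3. The (E)‑C=C is cut by Julia–Kocienski olefination into a ring B hexyl tetrazolyl sulfone (from 3,5‑dihydroxybenzaldehyde) and 8‑bromooctanal.
4. Ring order: ring B is bought and carried as its bis(methoxymethyl) ether, the four‑membered ring is bought, ring A is the only ring formed (step 11), and acid removes the two acetals last.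

Key step: step 11

Assumption: 3‑ethoxycyclobut‑2‑en‑1‑one, (4‑carboxybutyl)triphenylphosphonium bromide and 8‑bromooctan‑1‑ol are purchased; the Z/E mixture from step 2 is carried on unseparated because step 3 removes that alkene.

**Route**

Step 1
Reactants: 1 3,5‑dihydroxybenzaldehyde
Product: 2 3,5‑bis(methoxymethoxy)benzaldehyde
Conditions: MOMCl (2.5 equiv), i‑Pr2NEt (3 equiv), DMF, 0 °C → rt
Reagents that add atoms: chloromethyl methyl ether, COCCl
Why: Williamson‑type O‑alkylation of both phenols by the highly electrophilic chloromethyl ether gives aryl acetals that resist the ylide, hydride, amide‑base and Grignard steps ahead and leave under mild acid at the end.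

Step 2
Reactants: 2 3,5‑bis(methoxymethoxy)benzaldehyde; 3 (4‑carboxybutyl)triphenylphosphonium bromide
Product: 5 6‑[3,5‑bis(methoxymethoxy)phenyl]hex‑5‑enoic acid (Z/E mixture), via phosphorus ylide 4 (not isolated)
Conditions: 3 (1.3 equiv), NaN(SiMe3)2 (2.6 equiv), THF, 0 °C; then 2, 0 °C → rt; 1 M aq HCl to pH 4, 0 °C
Reagents that add atoms: none
Why: Wittig olefination of an aromatic aldehyde by the non‑stabilised carboxylate ylide (two equivalents of base) joins five chain carbons in one operation, and the alkene geometry is of no consequence.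

Step 3
Reactants: 5 6‑[3,5‑bis(methoxymethoxy)phenyl]hex‑5‑enoic acid
Product: 6 6‑[3,5‑bis(methoxymethoxy)phenyl]hexanoic acid
Conditions: H2 (1 atm), 10% Pd/C, EtOAc, rt
Reagents that add atoms: none
Why: Heterogeneous catalytic hydrogenation saturates the styrenyl C=C, while aryl acetals and the acid are inert and no other alkene is yet present.

Step 4
Reactants: 6 6‑[3,5‑bis(methoxymethoxy)phenyl]hexanoic acid
Product: 7 6‑[3,5‑bis(methoxymethoxy)phenyl]hexan‑1‑ol
Conditions: LiAlH4, THF, 0 °C → rt; H2O, aq NaOH work‑up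
Reagents that add atoms: none
Why: Hydride reduction of the carboxylic acid to the primary alcohol, with the acetals untouched by LiAlH4.

Step 5
Reactants: 7 6‑[3,5‑bis(methoxymethoxy)phenyl]hexan‑1‑ol
Product: 8 5‑({6‑[3,5‑bis(methoxymethoxy)phenyl]hexyl}sulfanyl)‑1‑phenyl‑1H‑tetrazole
Conditions: 1‑phenyl‑1H‑tetrazole‑5‑thiol, PPh3, DIAD, THF, 0 °C → rt
Reagents that add atoms: 1‑phenyl‑1H‑tetrazole‑5‑thiol, Sc1nnnn1-c1ccccc1
Why: Mitsunobu reaction, in which the acidic heteroaryl thiol displaces the primary alkoxyphosphonium ion in a clean SN2 step.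

Step 6
Reactants: 8 5‑({6‑[3,5‑bis(methoxymethoxy)phenyl]hexyl}sulfanyl)‑1‑phenyl‑1H‑tetrazole
Product: 9 5‑({6‑[3,5‑bis(methoxymethoxy)phenyl]hexyl}sulfonyl)‑1‑phenyl‑1H‑tetrazole
Conditions: (NH4)6Mo7O24·4H2O (10 mol %), 30% aq H2O2, EtOH, 0 °C → rt
Reagents that add atoms: hydrogen peroxide, OO
Why: Molybdate‑catalysed peroxide oxidation takes the sulfide through the sulfoxide to the sulfone, and the substrate holds no other oxidisable group.

Step 7
Reactants: 10 8‑bromooctan‑1‑ol
Product: 11 8‑bromooctanal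
Conditions: TEMPO (10 mol %), PhI(OAc)2 (1.1 equiv), CH2Cl2, rt
Reagents that add atoms: none
Why: Oxoammonium (TEMPO) catalysed oxidation of a primary alcohol stops at the aldehyde and does not touch the primary bromide.

Step 8
Reactants: 9 5‑({6‑[3,5‑bis(methoxymethoxy)phenyl]hexyl}sulfonyl)‑1‑phenyl‑1H‑tetrazole; 11 8‑bromooctanal
Product: 13 (E)‑1‑(14‑bromotetradec‑6‑en‑1‑yl)‑3,5‑bis(methoxymethoxy)benzene, via potassium sulfonyl carbanion 12 (not isolated)
Conditions: 9, KN(SiMe3)2 (1.05 equiv), DME, −60 °C; then 11 (1.2 equiv), −60 °C → rt; sat. aq NH4Cl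
Reagents that add atoms: none
Why: Julia–Kocienski olefination, in which the potassium carbanion in DME should add to the aldehyde mainly in the anti sense and the stereospecific Smiles rearrangement and loss of SO2 and tetrazololate then give the E alkene, while the low temperature keeps the carbanion from displacing the primary bromide.

Step 9
Reactants: 13 (E)‑1‑(14‑bromotetradec‑6‑en‑1‑yl)‑3,5‑bis(methoxymethoxy)benzene; 14 3‑ethoxycyclobut‑2‑en‑1‑one
Product: 17 3‑{(E)‑14‑[3,5‑bis(methoxymethoxy)phenyl]tetradec‑8‑en‑1‑yl}cyclobut‑2‑en‑1‑one, via Grignard reagent 15 (not isolated), via cyclobutenol adduct 16 (not isolated)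
Conditions: Mg, THF, 40 °C; then 14 (1.3 equiv), THF, −78 → 0 °C; then 1 M aq HCl, 0 °C, 20 min
Reagents that add atoms: water, O
Why: Stork–Danheiser‑type sequence on a vinylogous ester, in which the primary Grignard reagent adds 1,2 to the carbonyl group (enolisation toward a cyclobutadienolate being disfavoured) and brief cold acid ionises the tertiary allylic alcohol, water enters at the ethoxy carbon and ethanol leaves to give the transposed enone, conditions short and mild enough for the aryl acetals and blind to the chain C=C.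

Step 10
Reactants: 18 chloroacetaldehyde dimethyl acetal
Product: 20 methoxyacetylene, via sodium methoxyacetylide 19 (not isolated)
Conditions: NaNH2 (3 equiv), NH3 (l), −33 °C; NH3 evaporated; sat. aq NaCl, −70 °C → rt; distilled (bp ca. 23 °C) into cold toluene
Reagents that add atoms: none
Why: Base‑induced double β‑elimination, in which amide removes methanol and HCl from the α‑chloroacetal and the third equivalent holds the ynol ether as its acetylide until the aqueous quench, the classical preparation of this alkyne.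

Step 11
Reactants: 17 3‑{(E)‑14‑[3,5‑bis(methoxymethoxy)phenyl]tetradec‑8‑en‑1‑yl}cyclobut‑2‑en‑1‑one; 20 methoxyacetylene
Product: 25 3‑{(E)‑14‑[3,5‑bis(methoxymethoxy)phenyl]tetradec‑8‑en‑1‑yl}‑5‑methoxyphenol, via vinylketene 21 (not isolated), via alkenylcyclobutenone 22 (not isolated), via dienylketene 23 (not isolated), via cyclohexadienone 24 (not isolated)
Conditions: 20 (3 equiv), toluene, sealed tube, 80 °C
Reagents that add atoms: none
Why: At 80 °C cyclobutenone 17 opens reversibly by a 4π electrocyclic process to vinylketene 21, whose ketene C=C adds [2+2] to the electron‑rich alkyne 20 to give alkenylcyclobutenone 22. A second 4π opening gives dienylketene 23, and ring A closes by a thermally allowed disrotatory 6π electrocyclisation (ketene carbon to the terminal methylene) to cyclohexadienone 24, which tautomerises to phenol 25. The closest known reaction type is the thermal aromatic annulation of 3‑alkylcyclobutenones with alkoxyacetylenes (Danheiser benzannulation). No stereocentre is created, since the sp3 centre of 22 is transient, and the neutral thermal conditions leave the E alkene and the acetals alone. The step needs regiocontrol in the [2+2] event and chemoselectivity over the chain C=C: the polarised ynol ether bonds through its unsubstituted nucleophilic carbon to the electrophilic ketene carbon, which places OMe meta to both OH and the chain, and a trans‑dialkyl alkene is a far poorer ketenophile than an ynol ether used in excess.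

Step 12
Reactants: 25 3‑{(E)‑14‑[3,5‑bis(methoxymethoxy)phenyl]tetradec‑8‑en‑1‑yl}‑5‑methoxyphenol
Product: 26 5‑[(E)‑14‑(3‑hydroxy‑5‑methoxyphenyl)tetradec‑6‑en‑1‑yl]benzene‑1,3‑diol
Conditions: 3 M aq HCl, MeOH, 45 °C
Reagents that add atoms: none
Why: Acid‑catalysed acetal methanolysis frees the two ring B phenols as dimethoxymethane forms, while the aryl methyl ether and the isolated E alkene are inert to dilute acid.

**Compound list**
1 | 3,5‑dihydroxybenzaldehyde | O=Cc1cc(O)cc(O)c1 | starting material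
2 | 3,5‑bis(methoxymethoxy)benzaldehyde | O=Cc1cc(OCOC)cc(OCOC)c1 | intermediate
3 | (4‑carboxybutyl)triphenylphosphonium bromide | OC(=O)CCCC[P+](c1ccccc1)(c1ccccc1)c1ccccc1.[Br-] | starting material
4 | sodium 5‑(triphenylphosphoranylidene)pentanoate (ylide) | [Na+].[O-]C(=O)CCCC=P(c1ccccc1)(c1ccccc1)c1ccccc1 | intermediate (not isolated)
5 | 6‑[3,5‑bis(methoxymethoxy)phenyl]hex‑5‑enoic acid, Z/E mixture (Z isomer drawn) | OC(=O)CCC/C=C\c1cc(OCOC)cc(OCOC)c1 | intermediate
6 | 6‑[3,5‑bis(methoxymethoxy)phenyl]hexanoic acid | OC(=O)CCCCCc1cc(OCOC)cc(OCOC)c1 | intermediate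
7 | 6‑[3,5‑bis(methoxymethoxy)phenyl]hexan‑1‑ol | OCCCCCCc1cc(OCOC)cc(OCOC)c1 | intermediate
8 | 5‑({6‑[3,5‑bis(methoxymethoxy)phenyl]hexyl}sulfanyl)‑1‑phenyl‑1H‑tetrazole | COCOc1cc(CCCCCCSc2nnnn2-c2ccccc2)cc(OCOC)c1 | intermediate
9 | 5‑({6‑[3,5‑bis(methoxymethoxy)phenyl]hexyl}sulfonyl)‑1‑phenyl‑1H‑tetrazole | COCOc1cc(CCCCCCS(=O)(=O)c2nnnn2-c2ccccc2)cc(OCOC)c1 | intermediate
10 | 8‑bromooctan‑1‑ol | OCCCCCCCCBr | starting material
11 | 8‑bromooctanal | O=CCCCCCCCBr | intermediate
12 | potassium salt of sulfone 9 deprotonated at the carbon next to sulfur | [K+].COCOc1cc(CCCCC[CH-]S(=O)(=O)c2nnnn2-c2ccccc2)cc(OCOC)c1 | intermediate (not isolated)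
13 | (E)‑1‑(14‑bromotetradec‑6‑en‑1‑yl)‑3,5‑bis(methoxymethoxy)benzene | BrCCCCCCC/C=C/CCCCCc1cc(OCOC)cc(OCOC)c1 | intermediate
14 | 3‑ethoxycyclobut‑2‑en‑1‑one | CCOC1=CC(=O)C1 | starting material
15 | {(E)‑14‑[3,5‑bis(methoxymethoxy)phenyl]tetradec‑8‑en‑1‑yl}magnesium bromide | Br[Mg]CCCCCCC/C=C/CCCCCc1cc(OCOC)cc(OCOC)c1 | intermediate (not isolated)
16 | 1‑{(E)‑14‑[3,5‑bis(methoxymethoxy)phenyl]tetradec‑8‑en‑1‑yl}‑3‑ethoxycyclobut‑2‑en‑1‑ol, racemic (present as its bromomagnesium alkoxide) | CCOC1=CC(O)(CCCCCCC/C=C/CCCCCc2cc(OCOC)cc(OCOC)c2)C1 | intermediate (not isolated)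
17 | 3‑{(E)‑14‑[3,5‑bis(methoxymethoxy)phenyl]tetradec‑8‑en‑1‑yl}cyclobut‑2‑en‑1‑one | O=C1CC(CCCCCCC/C=C/CCCCCc2cc(OCOC)cc(OCOC)c2)=C1 | intermediate (key‑step precursor)
18 | chloroacetaldehyde dimethyl acetal | COC(CCl)OC | starting material
19 | sodium methoxyacetylide | [Na+].[C-]#COC | intermediate (not isolated)
20 | methoxyacetylene | COC#C | intermediate
21 | vinylketene O=C=CH–C(=CH2)–R, R = (E)‑14‑[3,5‑bis(methoxymethoxy)phenyl]tetradec‑8‑en‑1‑yl | O=C=CC(=C)CCCCCCC/C=C/CCCCCc1cc(OCOC)cc(OCOC)c1 | intermediate (not isolated)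
22 | 3‑methoxy‑4‑[C(=CH2)–R]cyclobut‑2‑en‑1‑one, racemic, R as in 21 | O=C1C=C(OC)C1C(=C)CCCCCCC/C=C/CCCCCc1cc(OCOC)cc(OCOC)c1 | intermediate (not isolated)
23 | dienylketene O=C=CH–C(OMe)=CH–C(=CH2)–R, ketenyl and alkenyl groups cis across the central C=C, R as in 21 | O=C=C/C(OC)=C\C(=C)CCCCCCC/C=C/CCCCCc1cc(OCOC)cc(OCOC)c1 | intermediate (not isolated)
24 | 3‑methoxy‑5‑R‑cyclohexa‑2,4‑dien‑1‑one, R as in 21 | O=C1C=C(OC)C=C(CCCCCCC/C=C/CCCCCc2cc(OCOC)cc(OCOC)c2)C1 | intermediate (not isolated)
25 | 3‑{(E)‑14‑[3,5‑bis(methoxymethoxy)phenyl]tetradec‑8‑en‑1‑yl}‑5‑methoxyphenol | COc1cc(O)cc(CCCCCCC/C=C/CCCCCc2cc(OCOC)cc(OCOC)c2)c1 | intermediate (key‑step product)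
26 | 5‑[(E)‑14‑(3‑hydroxy‑5‑methoxyphenyl)tetradec‑6‑en‑1‑yl]benzene‑1,3‑diol | COc1cc(O)cc(CCCCCCC/C=C/CCCCCc2cc(O)cc(O)c2)c1 | target

**Step count**
Total: 12 steps. Longest linear sequence: 10 steps (1, 2, 3, 4, 5, 6, 8, 9, 11, 12); steps 7 and 10 are single‑step side branches.

**Steps most likely to fail**

Step 11. The capture of vinylketene 21 by the ynol ether may lose out to other processes: acylation of phenol 25 as it forms, ketene dimerisation, and loss or polymerisation of the low‑boiling alkyne before it reacts. Conversion to the arene would then stall. A basic methanol work‑up would return any O‑acylated 25, but if the annulation itself fails, ring A would be bought instead of built. Setting out from bromide 13, Grignard reagent 15 would be formed as in step 9 and cross‑coupled (Kumada–Corriu coupling, Pd(dppf)Cl2, THF, reflux) with tert‑butyl(3‑bromo‑5‑methoxyphenoxy)dimethylsilane F1. F1 would be made from commercial 3‑bromo‑5‑methoxyphenol with t‑BuMe2SiCl and imidazole in DMF. The coupling should give the silyl ether of 25, tert‑butyl(3‑{(E)‑14‑[3,5‑bis(methoxymethoxy)phenyl]tetradec‑8‑en‑1‑yl}‑5‑methoxyphenoxy)dimethylsilane F2, and Bu4NF in THF would then rejoin the route at 25.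

Step 9. Magnesium insertion into the long‑chain bromide may be sluggish and accompanied by Wurtz‑type homocoupling, leaving too little organometallic for the 1,2‑addition. The fallback changes the way the nucleophile is made. Setting out from 13, NaI in refluxing acetone would give (E)‑1‑(14‑iodotetradec‑6‑en‑1‑yl)‑3,5‑bis(methoxymethoxy)benzene F3. Iodine–lithium exchange with t‑BuLi (2 equiv, pentane/Et2O, −78 °C) is fast enough at this temperature to outrun metalation of the ring B C–H between the two acetal oxygens, and would give {(E)‑14‑[3,5‑bis(methoxymethoxy)phenyl]tetradec‑8‑en‑1‑yl}lithium F4. F4 would be added at once to 14 at −78 °C; the lithium alkoxide of 16 is hydrolysed with cold dilute HCl as before, and the route is rejoined at 17.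

Step 8. The addition of carbanion 12 to the aldehyde may be incompletely anti‑selective, so that some Z alkene forms that would be hard to remove, and the carbanion may be C‑alkylated by the primary bromide. The fallback builds the alkene stereospecifically. Setting out from alcohol 7, TEMPO/PhI(OAc)2 oxidation would give 6‑[3,5‑bis(methoxymethoxy)phenyl]hexanal F5. Ohira–Bestmann homologation (dimethyl (1‑diazo‑2‑oxopropyl)phosphonate, K2CO3, MeOH) would give 1‑(hept‑6‑yn‑1‑yl)‑3,5‑bis(methoxymethoxy)benzene F6. Syn hydrozirconation with Cp2Zr(H)Cl in THF would give the (E)‑alkenylzirconocene chloride F7, and iodinolysis with I2 would give (E)‑1‑(7‑iodohept‑6‑en‑1‑yl)‑3,5‑bis(methoxymethoxy)benzene F8 with retention. Separately, 7‑bromohept‑1‑ene and 9‑BBN‑H in THF would give 9‑(7‑bromoheptyl)‑9‑borabicyclo[3.3.1]nonane F9. B‑alkyl Suzuki–Miyaura coupling of F8 with F9 (Pd(dppf)Cl2, K3PO4, DMF/THF/H2O, rt) proceeds with retention at the alkenyl carbon and should spare the unactivated alkyl bromide, rejoining the route at 13.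

**Further compounds**
F1 | step 11 | tert‑butyl(3‑bromo‑5‑methoxyphenoxy)dimethylsilane | COc1cc(Br)cc(O[Si](C)(C)C(C)(C)C)c1
F2 | step 11 | tert‑butyl(3‑{(E)‑14‑[3,5‑bis(methoxymethoxy)phenyl]tetradec‑8‑en‑1‑yl}‑5‑methoxyphenoxy)dimethylsilane | COc1cc(O[Si](C)(C)C(C)(C)C)cc(CCCCCCC/C=C/CCCCCc2cc(OCOC)cc(OCOC)c2)c1
F3 | step 9 | (E)‑1‑(14‑iodotetradec‑6‑en‑1‑yl)‑3,5‑bis(methoxymethoxy)benzene | ICCCCCCC/C=C/CCCCCc1cc(OCOC)cc(OCOC)c1
F4 | step 9 | {(E)‑14‑[3,5‑bis(methoxymethoxy)phenyl]tetradec‑8‑en‑1‑yl}lithium | [Li]CCCCCCC/C=C/CCCCCc1cc(OCOC)cc(OCOC)c1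
F5 | step 8 | 6‑[3,5‑bis(methoxymethoxy)phenyl]hexanal | O=CCCCCCc1cc(OCOC)cc(OCOC)c1
F6 | step 8 | 1‑(hept‑6‑yn‑1‑yl)‑3,5‑bis(methoxymethoxy)benzene | C#CCCCCCc1cc(OCOC)cc(OCOC)c1
F7 | step 8 | chlorobis(cyclopentadienyl){(E)‑7‑[3,5‑bis(methoxymethoxy)phenyl]hept‑1‑en‑1‑yl}zirconium | Cl[Zr](/C=C/CCCCCc1cc(OCOC)cc(OCOC)c1)(C1C=CC=C1)C1C=CC=C1
F8 | step 8 | (E)‑1‑(7‑iodohept‑6‑en‑1‑yl)‑3,5‑bis(methoxymethoxy)benzene | I/C=C/CCCCCc1cc(OCOC)cc(OCOC)c1
F9 | step 8 | 9‑(7‑bromoheptyl)‑9‑borabicyclo[3.3.1]nonane | BrCCCCCCCB1C2CCCC1CCC2
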